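## Plan

1. Carotenoid numbering is used. The cuts are C11=C12 (last Wittig), then C11'=C12' (Wittig with the C10 dialdehyde) and C6'–C7' (Sonogashira) in the acetylenic half, and C9=C10 (Horner–Wadsworth–Emmons) and C7=C8 (lactol Wittig) in the triol half.
2. Enabling feature: on ring C1–C6 the oxygen on C3 and the chain carbon C7 on C6 are 1,4-cis, so they can be tied as an O–C7(=O) lactone. Ring C1–C6 is then the carbocycle of a 2-oxabicyclo[2.2.2]octan-3-one, the adduct of a 2-pyrone.
3. Forward, ring first: 3-hydroxy-4-methyl-2-pyrone (C3–C6, C7 and the 5-methyl) and methacrolein (C1=C2, an isobutene unit activated by CHO) form C2–C3 and C1–C6 in one base-catalysed [4+2]. The CHO is then reduced to the second C1 methyl and the lactone bridge is opened to 3-OH and the C7 aldehyde.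
4. Chain: C7 aldehyde → C13 enone → C15 aldehyde; actinol → enol triflate → C15 enyne salt → C25 salt; union at C11=C12.
5. Stereochemistry: C3 and C6 come from the catalyst-controlled cycloaddition (relative configuration locked by the bridge), C5 from hydration on the face of the lactone bridge, C3' from (4R,6R)-actinol. The double bonds are E from stabilised or equilibrating olefinations.

Key step: step 5

Assumption: compounds 21, 25 and 29 are taken as purchasable, and the thiourea pseudoenantiomer is taken to be the one that delivers the (1S,4R) series in step 5.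

## Route

Step 1
Reactants: 1 diethyl 2-methyl-3-oxobutanedioate; 2 3-bromoprop-1-ene
Product: 3 diethyl 2-methyl-3-oxo-2-(prop-2-en-1-yl)butanedioate (racemic)
Conditions: K2CO3, acetone, 56 °C
Reagents that add atoms: none
Why: C-alkylation of the doubly activated methine of a β-keto ester with an allylic bromide is a standard acetoacetic-ester-type alkylation; the quaternary centre is racemic and disappears in step 2.

Step 2
Reactants: 3 diethyl 2-methyl-3-oxo-2-(prop-2-en-1-yl)butanedioate
Product: 4 3-methyl-2-oxohex-5-enoic acid (racemic)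
Conditions: 10% aq. H2SO4, 100 °C
Reagents that add atoms: water, O
Why: Acid hydrolysis of both esters and decarboxylation of the β-keto acid is the classical oxalyl-ester route to α-keto acids; the terminal alkene should survive dilute acid.

Step 3
Reactants: 4 3-methyl-2-oxohex-5-enoic acid
Product: 6 4-methyl-2-oxo-2H-pyran-3-yl acetate, via 3-methyl-2,5-dioxopentanoic acid 5 (not isolated)
Conditions: O3, pyridine, CH2Cl2, −78 °C; evaporate; then Ac2O, pyridine, 60 °C
Reagents that add atoms: ozone, [O-][O+]=O; acetic anhydride, CC(=O)OC(C)=O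
Why: Pyridine-buffered ozonolysis should give the aldehyde without build-up of peroxides, and acetic anhydride then closes the δ-aldehydo acid to the enol lactone and acetylates the enolised α-keto group, the acetylative cyclodehydration known from the conversion of hexaric acids into 3-acetoxy-2-pyrones.

Step 4
Reactants: 6 4-methyl-2-oxo-2H-pyran-3-yl acetate
Product: 7 3-hydroxy-4-methyl-2H-pyran-2-one
Conditions: 2 M HCl, THF, 50 °C
Reagents that add atoms: none
Why: Acid hydrolysis of an enol acetate; 3-hydroxy-2-pyrones are stable to aqueous acid.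

Step 5
Reactants: 7 3-hydroxy-4-methyl-2H-pyran-2-one; 8 2-methylprop-2-enal
Product: 9 (1S,4R)-4-hydroxy-5,8-dimethyl-3-oxo-2-oxabicyclo[2.2.2]oct-7-ene-5-carbaldehyde (either or both epimers at C5 of the bicycle)
Conditions: N-[3,5-bis(trifluoromethyl)phenyl]-N'-(9-deoxy-epi-quinin-9-yl or 9-deoxy-epi-quinidin-9-yl)thiourea (10 mol %, whichever pseudoenantiomer leads to the (1S,4R) series), CH2Cl2, −20 °C → rt
Reagents that add atoms: none
Why: The quinuclidine nitrogen deprotonates the 3-OH of 7 to a 3-oxidopyrone (a vinylogous enolate) while the thiourea binds the formyl group of 8; pyrone C6 adds to the CH2 terminus of 8 and the resulting enolate closes on pyrone C3, a base-catalysed Diels–Alder reaction (Michael–aldol in the stepwise picture) that is the known behaviour of 3-hydroxy-2-pyrones with acrylic dienophiles under cinchona catalysis. The carbocyclic six-membered ring is closed by this [4+2] cycloaddition (second bond by 6-exo-trig aldol closure if stepwise), which forms the CH2–CH(O) bond and the quaternary C–C(OH) bond in one operation and keeps the pyrone O–C(=O) unit as a lactone bridge. The two bridgehead stereocentres cannot vary relative to each other, because the lactone bridge spans one face and so holds the lactone oxygen and the carbonyl carbon cis and the bridgehead hydroxyl trans to that oxygen; their absolute sense should follow from the face of the bound dienolate that the catalyst leaves open. The quaternary centre that carries CH3 and CHO forms without control, which is of no consequence because CHO becomes the second methyl group in step 6. The selectivity needed is regiochemical, CH2 to pyrone C6 and the substituted carbon to pyrone C3, and polarity secures it, since C6 is the nucleophilic γ-terminus of the dienolate and CH2 the electrophilic β-carbon of the enal. The formyl group and the lactone bridge are helpers that steps 6 and 8 take out.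

Step 6
Reactants: 9 (1S,4R)-4-hydroxy-5,8-dimethyl-3-oxo-2-oxabicyclo[2.2.2]oct-7-ene-5-carbaldehyde
Product: 11 (1S,4S)-4-hydroxy-5,8,8-trimethyl-2-oxabicyclo[2.2.2]oct-5-en-3-one, via tosylhydrazone 10 (not isolated)
Conditions: TsNHNH2, CHCl3, 4 Å MS, rt; then catecholborane, 0 °C; then NaOAc·3H2O, 60 °C
Reagents that add atoms: none
Why: Caglioti-type reduction of an aldehyde tosylhydrazone with catecholborane, followed by acetate-induced loss of sulfinate and N2, should turn CHO into CH3 under near-neutral conditions below 60 °C, which avoids retro-aldol cleavage and CO2 extrusion; lactone, alkene and bridgeheads are untouched.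

Step 7
Reactants: 11 (1S,4S)-4-hydroxy-5,8,8-trimethyl-2-oxabicyclo[2.2.2]oct-5-en-3-one
Product: 12 (1S,4S,5S)-4,5-dihydroxy-5,8,8-trimethyl-2-oxabicyclo[2.2.2]octan-3-one
Conditions: Co(acac)2 (20 mol %), PhSiH3, O2 (1 atm), THF, rt
Reagents that add atoms: dioxygen, O=O
Why: Mukaiyama hydration puts OH on the more substituted alkene carbon; the tertiary radical should be trapped on the face of the lactone bridge because the other face is blocked by the syn methyl group of the neighbouring CMe2 carbon, which sets C5 with OH cis to the lactone oxygen and trans to the bridgehead OH.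

Step 8
Reactants: 12 (1S,4S,5S)-4,5-dihydroxy-5,8,8-trimethyl-2-oxabicyclo[2.2.2]octan-3-one
Product: 13 (1S,4S,5S)-5,8,8-trimethyl-2-oxabicyclo[2.2.2]octane-3,4,5-triol (lactol, both C3 epimers)
Conditions: iBu2AlH (3.5 equiv), CH2Cl2, −78 °C; aq. KNaC4H4O6
Reagents that add atoms: none
Why: iBu2AlH reduction of a lactone should stop at the aluminium hemiacetal at −78 °C; the two tertiary hydroxyls only consume hydride.

Step 9
Reactants: 13 (1S,4S,5S)-5,8,8-trimethyl-2-oxabicyclo[2.2.2]octane-3,4,5-triol; 14 1-(triphenyl-λ5-phosphanylidene)propan-2-one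
Product: 15 (3E)-4-[(1S,2S,4S)-1,2,4-trihydroxy-2,6,6-trimethylcyclohexyl]but-3-en-2-one
Conditions: toluene, PhCO2H (cat.), 90 °C
Reagents that add atoms: none
Why: Wittig olefination of a lactol through its open hydroxy-aldehyde form with a keto-stabilised ylide needs no base and should give the (E)-enone; the base-free medium avoids retro-aldol cleavage of the β-hydroxy aldehyde, and ring opening releases the C3 hydroxyl.

Step 10
Reactants: 15 (3E)-4-[(1S,2S,4S)-1,2,4-trihydroxy-2,6,6-trimethylcyclohexyl]but-3-en-2-one; 16 diethyl (cyanomethyl)phosphonate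
Product: 18 (2E,4E)-3-methyl-5-[(1S,2S,4S)-1,2,4-trihydroxy-2,6,6-trimethylcyclohexyl]penta-2,4-dienenitrile, via sodium phosphonate anion 17 (not isolated)
Conditions: NaH (1.0 equiv to 16), THF, 0 °C; then 15, 0 °C → rt
Reagents that add atoms: none
Why: Horner–Wadsworth–Emmons reaction of a methyl ketone with a preformed cyanomethylphosphonate anion, as in ionone chemistry, should give mainly the (2E)-nitrile (the 2Z isomer is removed by chromatography); without excess base the hydroxyls stay protonated, which suppresses vinylogous retro-aldol fragmentation.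

Step 11
Reactants: 18 (2E,4E)-3-methyl-5-[(1S,2S,4S)-1,2,4-trihydroxy-2,6,6-trimethylcyclohexyl]penta-2,4-dienenitrile
Product: 20 (2E,4E)-3-methyl-5-[(1S,2S,4S)-1,2,4-trihydroxy-2,6,6-trimethylcyclohexyl]penta-2,4-dienal, via N-aluminated aldimine 19 (not isolated)
Conditions: iBu2AlH (5 equiv), CH2Cl2, −78 → −40 °C; then wet SiO2, aq. KNaC4H4O6
Reagents that add atoms: water, O
Why: iBu2AlH adds once to a conjugated nitrile and the aldimine is hydrolysed on work-up, the standard nitrile-to-aldehyde reduction of retinoid chemistry; the double-bond geometry should hold at low temperature.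

Step 12
Reactants: 21 (4R,6R)-4-hydroxy-2,2,6-trimethylcyclohexan-1-one
Product: 22 (4R,6R)-2,2,6-trimethyl-4-(triethylsilyloxy)cyclohexan-1-one
Conditions: Et3SiCl, imidazole, CH2Cl2, 0 °C → rt
Reagents that add atoms: chlorotriethylsilane, CC[Si](Cl)(CC)CC
Why: Routine silylation of a secondary alcohol, needed so that the next step sulfonylates only the enolate.

Step 13
Reactants: 22 (4R,6R)-2,2,6-trimethyl-4-(triethylsilyloxy)cyclohexan-1-one
Product: 24 (4R)-2,6,6-trimethyl-4-(triethylsilyloxy)cyclohex-1-en-1-yl trifluoromethanesulfonate, via potassium enolate 23 (not isolated)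
Conditions: KN(SiMe3)2, THF, −78 °C; then PhNTf2, −78 → 0 °C
Reagents that add atoms: N-phenylbis(trifluoromethanesulfonimide), O=S(=O)(N(c1ccccc1)S(=O)(=O)C(F)(F)F)C(F)(F)F
Why: Deprotonation at the only enolisable α-carbon and O-sulfonylation give a single tetrasubstituted enol triflate; the C6 stereocentre of 22 disappears and C4 is untouched.

Step 14
Reactants: 24 (4R)-2,6,6-trimethyl-4-(triethylsilyloxy)cyclohex-1-en-1-yl trifluoromethanesulfonate; 25 (2E)-3-methylpent-2-en-4-yn-1-ol
Product: 26 (2E)-3-methyl-5-[(4R)-2,6,6-trimethyl-4-(triethylsilyloxy)cyclohex-1-en-1-yl]pent-2-en-4-yn-1-ol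
Conditions: PdCl2(PPh3)2 (5 mol %), CuI (10 mol %), Et3N, DMF, 40 °C
Reagents that add atoms: none
Why: Sonogashira coupling of an enol triflate with a terminal enyne forms C6'–C7' directly at the alkyne oxidation level; the geometry of 25 is preserved.

Step 15
Reactants: 26 (2E)-3-methyl-5-[(4R)-2,6,6-trimethyl-4-(triethylsilyloxy)cyclohex-1-en-1-yl]pent-2-en-4-yn-1-ol
Product: 28 [(2E)-5-[(4R)-4-hydroxy-2,6,6-trimethylcyclohex-1-en-1-yl]-3-methylpent-2-en-4-yn-1-yl](triphenyl)phosphonium bromide, via desilylated enynediol 27 (not isolated)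
Conditions: PPh3·HBr (1.2 equiv), MeOH, rt
Reagents that add atoms: triphenylphosphine hydrobromide, [Br-].c1ccc(cc1)[PH+](c1ccccc1)c1ccccc1
Why: Acid methanolysis removes the triethylsilyl ether and the allylic alcohol is converted through its allylic cation into the primary phosphonium salt, the usual preparation of C15 Wittig salts.

Step 16
Reactants: 28 the C15 phosphonium bromide; 29 (2E,4E,6E)-2,7-dimethylocta-2,4,6-trienedial
Product: 31 (2E,4E,6E,8E,10E)-13-[(4R)-4-hydroxy-2,6,6-trimethylcyclohex-1-en-1-yl]-2,7,11-trimethyltrideca-2,4,6,8,10-pentaen-12-ynal, via C15 ylide 30 (not isolated)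
Conditions: NaOMe, MeOH/CH2Cl2, 0 °C → rt, 29 in excess (3 equiv); then heat in EtOAc
Reagents that add atoms: none
Why: Wittig reaction of a semi-stabilised allylic ylide with one formyl group of the symmetrical dialdehyde used in excess; the new C11'=C12' bond should be brought to E by thermal equilibration.

Step 17
Reactants: 31 the C25 aldehyde
Product: 32 (2E,4E,6E,8E,10E)-13-[(4R)-4-hydroxy-2,6,6-trimethylcyclohex-1-en-1-yl]-2,7,11-trimethyltrideca-2,4,6,8,10-pentaen-12-yn-1-ol
Conditions: NaBH4, MeOH/THF, 0 °C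
Reagents that add atoms: none
Why: Chemoselective 1,2-reduction of a polyenal by borohydride.

Step 18
Reactants: 32 the C25 alcohol
Product: 33 [(2E,4E,6E,8E,10E)-13-[(4R)-4-hydroxy-2,6,6-trimethylcyclohex-1-en-1-yl]-2,7,11-trimethyltrideca-2,4,6,8,10-pentaen-12-yn-1-yl](triphenyl)phosphonium bromide
Conditions: PPh3·HBr, MeOH/CH2Cl2, rt, dark
Reagents that add atoms: triphenylphosphine hydrobromide, [Br-].c1ccc(cc1)[PH+](c1ccccc1)c1ccccc1
Why: The same allylic alcohol to phosphonium salt conversion as in step 15, standard for apocarotenols.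

Step 19
Reactants: 33 the C25 phosphonium bromide; 20 (2E,4E)-3-methyl-5-[(1S,2S,4S)-1,2,4-trihydroxy-2,6,6-trimethylcyclohexyl]penta-2,4-dienal
Product: 35 (3S,5S,6S,3'R)-7',8'-didehydro-5,6-dihydro-β,β-carotene-3,5,6,3'-tetrol (all-E), via C25 ylide 34 (not isolated)
Conditions: 1,2-epoxybutane/EtOH, 65 °C, Ar, dark; then heat in EtOAc
Reagents that add atoms: none
Why: Wittig reaction under epoxide-mediated conditions, where bromide opens the epoxide and the alkoxide generates the ylide at low stationary concentration, so the triol aldehyde never meets free strong base; the C11=C12 bond should form as an E/Z mixture that equilibrates thermally to the all-E isomer, and no stereocentre is touched.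

## Compound list

1 | diethyl 2-methyl-3-oxobutanedioate | CCOC(=O)C(=O)C(C)C(=O)OCC | starting material
2 | 3-bromoprop-1-ene | C=CCBr | starting material
3 | diethyl 2-methyl-3-oxo-2-(prop-2-en-1-yl)butanedioate (racemic) | CCOC(=O)C(=O)C(C)(CC=C)C(=O)OCC | intermediate
4 | 3-methyl-2-oxohex-5-enoic acid (racemic) | C=CCC(C)C(=O)C(=O)O | intermediate
5 | 3-methyl-2,5-dioxopentanoic acid (racemic, not isolated) | O=CCC(C)C(=O)C(=O)O | intermediate
6 | 4-methyl-2-oxo-2H-pyran-3-yl acetate | CC(=O)OC1=C(C)C=COC1=O | intermediate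
7 | 3-hydroxy-4-methyl-2H-pyran-2-one | CC1=C(O)C(=O)OC=C1 | intermediate
8 | 2-methylprop-2-enal | CC(=C)C=O | starting material
9 | (1S,4R)-4-hydroxy-5,8-dimethyl-3-oxo-2-oxabicyclo[2.2.2]oct-7-ene-5-carbaldehyde (C5 epimers) | O=C3[C@]2(O)C(C)(C=O)C[C@H](O3)C=C2C | intermediate
10 | 4-methylbenzenesulfonylhydrazone of 9 (not isolated) | O=C3[C@]2(O)C(C)(C=NNS(=O)(=O)c4ccc(C)cc4)C[C@H](O3)C=C2C | intermediate
11 | (1S,4S)-4-hydroxy-5,8,8-trimethyl-2-oxabicyclo[2.2.2]oct-5-en-3-one | O=C3[C@]2(O)C(C)(C)C[C@H](O3)C=C2C | intermediate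
12 | (1S,4S,5S)-4,5-dihydroxy-5,8,8-trimethyl-2-oxabicyclo[2.2.2]octan-3-one | O=C3[C@]2(O)C(C)(C)C[C@H](O3)C[C@]2(C)O | intermediate
13 | (1S,4S,5S)-5,8,8-trimethyl-2-oxabicyclo[2.2.2]octane-3,4,5-triol (C3 epimers) | OC3[C@]2(O)C(C)(C)C[C@H](O3)C[C@]2(C)O | intermediate
14 | 1-(triphenyl-λ5-phosphanylidene)propan-2-one | CC(=O)C=P(c1ccccc1)(c1ccccc1)c1ccccc1 | starting material
15 | (3E)-4-[(1S,2S,4S)-1,2,4-trihydroxy-2,6,6-trimethylcyclohexyl]but-3-en-2-one | CC(=O)/C=C/[C@]1(O)C(C)(C)C[C@H](O)C[C@]1(C)O | intermediate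
16 | diethyl (cyanomethyl)phosphonate | N#CCP(=O)(OCC)OCC | starting material
17 | sodium cyano(diethoxyphosphoryl)methanide (not isolated) | [Na+].N#C[CH-]P(=O)(OCC)OCC | intermediate
18 | (2E,4E)-3-methyl-5-[(1S,2S,4S)-1,2,4-trihydroxy-2,6,6-trimethylcyclohexyl]penta-2,4-dienenitrile | N#C/C=C(C)/C=C/[C@]1(O)C(C)(C)C[C@H](O)C[C@]1(C)O | intermediate
19 | aldimine of 20, N-aluminated in the flask (not isolated) | N=C/C=C(C)/C=C/[C@]1(O)C(C)(C)C[C@H](O)C[C@]1(C)O | intermediate
20 | (2E,4E)-3-methyl-5-[(1S,2S,4S)-1,2,4-trihydroxy-2,6,6-trimethylcyclohexyl]penta-2,4-dienal | O=C/C=C(C)/C=C/[C@]1(O)C(C)(C)C[C@H](O)C[C@]1(C)O | intermediate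
21 | (4R,6R)-4-hydroxy-2,2,6-trimethylcyclohexan-1-one | O=C1C(C)(C)C[C@H](O)C[C@H]1C | starting material
22 | (4R,6R)-2,2,6-trimethyl-4-(triethylsilyloxy)cyclohexan-1-one | O=C1C(C)(C)C[C@H](O[Si](CC)(CC)CC)C[C@H]1C | intermediate
23 | potassium (4R)-2,6,6-trimethyl-4-(triethylsilyloxy)cyclohex-1-en-1-olate (not isolated) | CC1=C([O-])C(C)(C)C[C@H](O[Si](CC)(CC)CC)C1.[K+] | intermediate
24 | (4R)-2,6,6-trimethyl-4-(triethylsilyloxy)cyclohex-1-en-1-yl trifluoromethanesulfonate | CC1=C(OS(=O)(=O)C(F)(F)F)C(C)(C)C[C@H](O[Si](CC)(CC)CC)C1 | intermediate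
25 | (2E)-3-methylpent-2-en-4-yn-1-ol | C#C/C(C)=C/CO | starting material
26 | (2E)-3-methyl-5-[(4R)-2,6,6-trimethyl-4-(triethylsilyloxy)cyclohex-1-en-1-yl]pent-2-en-4-yn-1-ol | CC1=C(C#C/C(C)=C/CO)C(C)(C)C[C@H](O[Si](CC)(CC)CC)C1 | intermediate
27 | (2E)-5-[(4R)-4-hydroxy-2,6,6-trimethylcyclohex-1-en-1-yl]-3-methylpent-2-en-4-yn-1-ol (not isolated) | CC1=C(C#C/C(C)=C/CO)C(C)(C)C[C@H](O)C1 | intermediate
28 | [(2E)-5-[(4R)-4-hydroxy-2,6,6-trimethylcyclohex-1-en-1-yl]-3-methylpent-2-en-4-yn-1-yl](triphenyl)phosphonium bromide | CC1=C(C#C/C(C)=C/C[P+](c2ccccc2)(c2ccccc2)c2ccccc2)C(C)(C)C[C@H](O)C1.[Br-] | intermediate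
29 | (2E,4E,6E)-2,7-dimethylocta-2,4,6-trienedial | O=C/C(C)=C/C=C/C=C(C)/C=O | starting material
30 | ylide of 28 (not isolated) | CC1=C(C#C/C(C)=C/C=P(c2ccccc2)(c2ccccc2)c2ccccc2)C(C)(C)C[C@H](O)C1 | intermediate
31 | (2E,4E,6E,8E,10E)-13-[(4R)-4-hydroxy-2,6,6-trimethylcyclohex-1-en-1-yl]-2,7,11-trimethyltrideca-2,4,6,8,10-pentaen-12-ynal | CC1=C(C#C/C(C)=C/C=C/C(C)=C/C=C/C=C(C)/C=O)C(C)(C)C[C@H](O)C1 | intermediate
32 | (2E,4E,6E,8E,10E)-13-[(4R)-4-hydroxy-2,6,6-trimethylcyclohex-1-en-1-yl]-2,7,11-trimethyltrideca-2,4,6,8,10-pentaen-12-yn-1-ol | CC1=C(C#C/C(C)=C/C=C/C(C)=C/C=C/C=C(C)/CO)C(C)(C)C[C@H](O)C1 | intermediate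
33 | triphenylphosphonium bromide of 32 (P on C1 of the chain) | CC1=C(C#C/C(C)=C/C=C/C(C)=C/C=C/C=C(C)/C[P+](c2ccccc2)(c2ccccc2)c2ccccc2)C(C)(C)C[C@H](O)C1.[Br-] | intermediate
34 | ylide of 33 (not isolated) | CC1=C(C#C/C(C)=C/C=C/C(C)=C/C=C/C=C(C)/C=P(c2ccccc2)(c2ccccc2)c2ccccc2)C(C)(C)C[C@H](O)C1 | intermediate
35 | (3S,5S,6S,3'R)-7',8'-didehydro-5,6-dihydro-β,β-carotene-3,5,6,3'-tetrol (all-E) | CC1=C(C#C/C(C)=C/C=C/C(C)=C/C=C/C=C(C)/C=C/C=C(C)/C=C/[C@]2(O)C(C)(C)C[C@H](O)C[C@]2(C)O)C(C)(C)C[C@H](O)C1 | target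

## Count and risks

Total step count: 19. Longest linear sequence: 12 steps (steps 1 to 11, then step 19).

Steps most likely to fail:

1. Step 5. The catalyst may discriminate the two faces of the dienolate poorly with an α-branched enal, so that the bridgeheads are set with low enantiomeric purity. The fallback sets out from 7 and 8 and comes back at 9. Triethylamine-catalysed cycloaddition in CH2Cl2 gives the racemic adduct F1. Condensation with (1R,2R)-N,N'-dimethyl-1,2-diphenylethane-1,2-diamine (Et2O, 4 Å MS) gives diastereomeric imidazolidines, which are separated by chromatography or crystallisation. The aminal of the (1S,4R) series F2 is hydrolysed with dilute aqueous HCl in Et2O to 9.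

2. Step 3. Peroxidic ozonolysis intermediates may decarboxylate the α-keto acid oxidatively, and the 1,4-dicarbonyl unit may close with loss of water to a furan instead of the enol lactone. The fallback sets out from 4 and comes back at 7, so that step 4 is not needed. Fischer esterification (EtOH, cat. H2SO4) gives ethyl 3-methyl-2-oxohex-5-enoate F3. Ozonolysis (O3, CH2Cl2, −78 °C; PPh3) gives ethyl 3-methyl-2,5-dioxopentanoate F4. DBU in THF should close the enol lactone by attack of the aldehyde enolate oxygen on the activated α-keto ester with loss of ethanol, and acidification gives 7.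

3. Step 9. The bridged lactol may open too little, and its neopentyl aldehyde may add the bulky keto-stabilised ylide too slowly, so that heating leads to decomposition. The fallback sets out from 13 and comes back at 15. Amine-catalysed aldol reaction with acetone (pyrrolidine, AcOH, acetone as solvent, rt) gives 4-hydroxy-4-[(1R,2S,4S)-1,2,4-trihydroxy-2,6,6-trimethylcyclohexyl]butan-2-one F5. F5 should lose water on warming in the same medium, by the iminium–enamine pathway of amine-catalysed Claisen–Schmidt condensations, to give 15.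

## Further compounds

F1 | step 5 | racemic 4-hydroxy-5,8-dimethyl-3-oxo-2-oxabicyclo[2.2.2]oct-7-ene-5-carbaldehyde | CC1=CC2CC(C)(C=O)C1(O)C(=O)O2
F2 | step 5 | (1S,4R)-5-[(4R,5R)-1,3-dimethyl-4,5-diphenylimidazolidin-2-yl]-4-hydroxy-5,8-dimethyl-2-oxabicyclo[2.2.2]oct-7-en-3-one | O=C3[C@]2(O)C(C)(C4N(C)[C@H](c5ccccc5)[C@@H](c5ccccc5)N4C)C[C@H](O3)C=C2C
F3 | step 3 | ethyl 3-methyl-2-oxohex-5-enoate | C=CCC(C)C(=O)C(=O)OCC
F4 | step 3 | ethyl 3-methyl-2,5-dioxopentanoate | O=CCC(C)C(=O)C(=O)OCC
F5 | step 9 | 4-hydroxy-4-[(1R,2S,4S)-1,2,4-trihydroxy-2,6,6-trimethylcyclohexyl]butan-2-one | CC(=O)CC(O)[C@]1(O)C(C)(C)C[C@H](O)C[C@]1(C)O
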